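**Abbreviations:** TBS = tert-butyldimethylsilyl, TES = triethylsilyl, Ar = 4-(TBS-oxy)phenyl.

## Structural features

The target is a fully substituted 1,4-benzoquinone (ring A) that carries two 4-hydroxyphenyl rings (rings B and C) on C2 and C5 through C–C bonds and two enol-ester oxygens on C3 and C6, so the core is centrosymmetric and achiral. Each ester is a six-carbon chain, C1 (ester carbonyl) to C6 (methyl), with a 2Z alkene and a trans-oxirane across C4–C5. C4 and C5 are adjacent stereocentres, both S; the two pairs are identical and far apart, with nothing between them to relay stereochemical information. The fragile groups are the acyloxyquinone (a vinylogous anhydride, open to acyl transfer, hydrolysis and perhydrolysis), the Z-enoates (isomerised to E by reversible nucleophilic addition or light), the vinyl oxiranes (opened by acid, by soft nucleophiles and by zerovalent palladium) and the free phenols next to a redox-active quinone. A Z-configured 4-hydroxy or 4,5-epoxy acid of this type lactonises easily, which makes a preformed epoxy acid a poor acyl donor. The carbon skeleton is therefore not the problem. The difficulty is to place four stereocentres on two arms of an achiral core without activating such an acid, and to unveil the acyloxyquinone only at the end. The plan exploits the hydroquinone-level bis-dienoate: with the two remaining ring A oxygens silylated, the C4=C5 E-alkenes are the only electron-rich, accessible π bonds, C2=C3 is deactivated by the ester, and ring A has neither a free position nor a free hydroxyl.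

## Logic of the disconnections

18 ⇒ 16 (through 17). In the retrosynthetic sense four O–Si bonds are added and ring A is taken to the hydroquinone level. The vinylogous anhydride is the most electrophilic part of 18 and should appear last. The gain is that ring A becomes an ordinary, fully substituted arene that tolerates an aqueous oxidant. The forward step must cleave four aryl silyl ethers without free phenoxide and then dehydrogenate under neutral conditions.

16 ⇒ 15. The C4–O and C5–O bonds of both oxiranes are cut. This puts all four stereocentres and both three-membered rings into one catalyst-controlled operation on an achiral precursor, and neither a Z-epoxy acid nor a Z-hydroxy enoate appears anywhere. The forward step needs site selectivity (C4=C5 over C2=C3), face selectivity from the catalyst on both arms, and tolerance of aryl esters and aryl silyl ethers.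

15 ⇒ 13 (through 14). The two O–Si bonds on ring A are cut and the ring returns to the quinone level. The quinone carbonyls mark which two of the four ring A oxygens carry silicon, so no choice among four similar oxygens arises. The forward step needs a reduction that spares the dienoates and a silylation of flanked phenols that is faster than an ortho acyl shift.

13 ⇒ 7 + 11 (through 12). Both acyl C–O bonds are cut. The route becomes convergent and the core and the arm are made separately. The forward step must activate 11 without loss of the 2Z geometry and must acylate oxygen only; the latter is assured because every carbon of ring A is substituted.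

11 ⇒ 10 ⇒ 8 + 9. The C2=C3 bond is cut. The 4E alkene comes ready-made from 8, and the 2Z alkene is made by a Z-selective phosphonate olefination. The hydrolysis must be mild enough to keep both geometries.

7 ⇒ 5 (through 6). The two aryl O–Si bonds are cut. The phenols of rings B and C must be masked before acylation and before the oxidant of the key step. The phenolic and enolic hydroxyls are differentiated by the very different lability of their silyl derivatives.

5 ⇒ 4 ⇒ 2 + 3. The two ring A–aryl C–C bonds (and the two O–CH3 bonds) are cut. Both aryl rings are introduced in one twofold cross-coupling with fixed regiochemistry, which consumes two molecules of 3 for each molecule of 2, and the methoxy groups are vinylogous esters that hydroxide replaces.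

2 ⇒ 1. Two C–OCH3 bonds are cut, which leads back to a commercial tetrahaloquinone through twofold addition–elimination.

## Other disconnections considered

**Alternative 1:** Ring A is cut at both bonds between an aryl-bearing carbon and a carbonyl carbon, so the ring arises from two molecules of one monomer.
- Forward step: S-ethyl 3-[4-(TBS-oxy)phenyl]-2-oxopropanethioate A2, made from 3-(4-hydroxyphenyl)-2-oxopropanoic acid A1, is enolised with MgBr2·OEt2 and iPr2NEt. Two Claisen condensations (C3 of each unit onto the thioester carbon of the other) would give 2,5-bis[4-(TBS-oxy)phenyl]-3,6-dihydroxy-1,4-benzoquinone A3, identical in constitution with 7.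
- In favour: one step builds ring A at the correct oxidation level, it needs no transition metal and no halogenated quinone, and the non-hydrolytic conditions should keep the aryl silyl ethers. A3 would arrive without the hydrolysis and resilylation of steps 3 and 4.
- Against: the ketone carbon of A2 is more electrophilic than its thioester carbon, so aldol-type dimerisation competes with the head-to-tail Claisen mode. Without an enzyme nothing in the substrate enforces the wanted mode, and the acidic, chelating product consumes base and MgBr2.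
- Comparison: on structure it reaches the same intermediate 7 and leaves the arms and stereocentres to the same later steps. On mechanism it is less predictable than the cross-coupling of step 2. On step economy it is equal or slightly better for the first part (about three operations to A3 against four to 7), and it is better in atom economy.

**Alternative 2:** Ring A is cut at the bond between a hydroxyl-bearing carbon and a methoxy-bearing carbon.
- Forward step: thermolysis of 4-hydroxy-3-methoxy-4-{2-methoxy-1-[4-(TBS-oxy)phenyl]ethenyl}-2-[4-(TBS-oxy)phenyl]cyclobut-2-en-1-one A4 opens the four-membered ring to a dienylketene. 6π-Electrocyclisation and tautomerisation would give 2,5-bis[4-(TBS-oxy)phenyl]-3,6-dimethoxybenzene-1,4-diol A5.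
- In favour: it is a neutral, thermal cascade of a well-understood type, with the position of every substituent fixed by the order of two organolithium additions to a squaric ester. It is the better plan where two different aryl rings are wanted, and it is the equal of the chosen plan in mechanistic reliability.
- Against: A5 is only the reduced form of 4 and would be oxidised to 4 to join the route. Reaching A4 needs an aryllithium addition, a rearrangement and a second addition of a 1-aryl-2-methoxyvinyl-lithium that must itself be made. Acylating the free hydroxyls of A5 directly is attractive on paper, but the methyl ethers would then need an oxidative demethylation with (NH4)2Ce(NO3)6 that the vinyl oxiranes and the electron-rich rings B and C would not survive.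
- Comparison: same structure as 4, several steps longer, no gain for the stereocentres.

**Alternative 3:** Both ring A–aryl bonds are cut and formed last.
- Forward step: 2,5-dihydroxy-1,4-benzoquinone A6 would be acylated twice with the Z-epoxy acid to 3,6-dioxocyclohexa-1,4-diene-1,4-diyl bis{(2Z)-3-[(2S,3S)-3-methyloxiran-2-yl]prop-2-enoate} A7. Aryl radicals from 3 (AgNO3, K2S2O8) would add to its two unsubstituted carbons to give the bis(TBS) ether of the target A8.
- In favour: it is the most convergent plan and the better one on step economy (about six steps). Ring A needs no protection or redox change, only two silyl ethers remain to be removed, and the regiochemistry is unambiguous because only two positions are free.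
- Against: A7 requires exactly the activated Z-epoxy acid that the chosen plan avoids. The stereocentres, the Z-enoates and the vinyl oxiranes would then meet aryl radicals and sulfate radical anion, for which the electron-poor C2=C3 alkenes are competing acceptors. The acyloxyquinone would stand in an aqueous, acidic oxidant, and the second arylation must occur at a crowded carbon next to an acyloxy group.
- Comparison: shorter, but the most sensitive functionality is carried through the least selective step, whereas the chosen plan installs it second to last under mild, catalyst-controlled conditions.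

Key step: step 9

## Route

Assumption: tetrabromo-1,4-benzoquinone is taken as the source of ring A because the C–Br bonds of 2 should enter the coupling of step 2 more readily than C–Cl bonds, and the L-configured ketone of step 9 is taken as purchasable (it is otherwise made from L-sorbose by a known sequence).

Step 1
Reactants: 1 tetrabromo-1,4-benzoquinone
Product: 2 2,5-dibromo-3,6-dimethoxy-1,4-benzoquinone
Conditions: NaOMe (2.1 equiv), MeOH, 0 °C to rt
Reagents that add atoms: sodium methoxide, C[O-].[Na+]
Why: Twofold addition–elimination (vinylogous acyl substitution); the first methoxy group deactivates its own enone arm, so the second methoxide should enter at the para-related carbon and give the 2,5-dibromo-3,6-dimethoxy isomer.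

Step 2
Reactants: 2 2,5-dibromo-3,6-dimethoxy-1,4-benzoquinone; 3 [4-(tert-butyldimethylsilyloxy)phenyl]boronic acid (2.4 equiv)
Product: 4 2,5-bis[4-(tert-butyldimethylsilyloxy)phenyl]-3,6-dimethoxy-1,4-benzoquinone
Conditions: 3 (2.4 equiv), PdCl2(dppf) (5 mol %; dppf = 1,1'-bis(diphenylphosphino)ferrocene), K3PO4, 1,4-dioxane, 90 °C
Reagents that add atoms: [4-(tert-butyldimethylsilyloxy)phenyl]boronic acid (second equivalent of 3), CC(C)(C)[Si](C)(C)Oc1ccc(B(O)O)cc1
Why: Twofold Suzuki–Miyaura coupling in which each of the two C–Br bonds of 2 takes up one molecule of 3, so two molecules of 3 are consumed per molecule of 2 and a slight excess covers protodeboronation. The C–Br bonds of 2 are vinylogous acyl bromides that should add readily to zerovalent palladium, and a non-aqueous phosphate base spares the silyl ethers and methoxy groups.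

Step 3
Reactants: 4 2,5-bis[4-(tert-butyldimethylsilyloxy)phenyl]-3,6-dimethoxy-1,4-benzoquinone
Product: 5 2,5-dihydroxy-3,6-bis(4-hydroxyphenyl)-1,4-benzoquinone (atromentin)
Conditions: 2 M NaOH, 1,4-dioxane/H2O, 60 °C; then 2 M HCl
Reagents that add atoms: sodium hydroxide, [Na+].[OH-]
Why: Hydrolysis of the vinylogous methyl esters by conjugate addition–elimination of hydroxide, which also cleaves both aryl silyl ethers; the resulting polyanion resists further attack and acidification should precipitate 5.

Step 4
Reactants: 5 2,5-dihydroxy-3,6-bis(4-hydroxyphenyl)-1,4-benzoquinone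
Product: 7 2,5-bis[4-(tert-butyldimethylsilyloxy)phenyl]-3,6-dihydroxy-1,4-benzoquinone, via tetrakis-silyl quinone 6 (not isolated)
Conditions: TBSCl (6 equiv), imidazole, DMF, rt; then THF/H2O/AcOH, rt
Reagents that add atoms: tert-butyldimethylsilyl chloride, CC(C)(C)[Si](C)(C)Cl
Why: Exhaustive silylation followed by selective hydrolysis; the two silyl groups on the enolic oxygens are vinylogous silyl esters and should fall off in dilute acetic acid, while the aryl silyl ethers are stable to it.

Step 5
Reactants: 8 (E)-but-2-enal; 9 methyl 2-[bis(2,2,2-trifluoroethoxy)phosphoryl]acetate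
Product: 10 methyl (2Z,4E)-hexa-2,4-dienoate
Conditions: KN(SiMe3)2, 18-crown-6, THF, −78 °C
Reagents that add atoms: none
Why: Still–Gennari olefination; the electron-poor phosphonate under dissociating conditions eliminates quickly from the kinetic adduct and should favour the 2Z enoate, while the E alkene of 8 is carried through unchanged.

Step 6
Reactants: 10 methyl (2Z,4E)-hexa-2,4-dienoate
Product: 11 (2Z,4E)-hexa-2,4-dienoic acid
Conditions: LiOH·H2O, THF/H2O, 0 °C to rt; then 1 M HCl to pH 3 at 0 °C
Reagents that add atoms: lithium hydroxide, [Li+].[OH-]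
Why: Ester saponification (acyl–oxygen cleavage) under mild conditions, cold and in the dark, should leave both alkene geometries intact; any E,E acid can be removed here by crystallisation or chromatography.

Step 7
Reactants: 11 (2Z,4E)-hexa-2,4-dienoic acid; 7 2,5-bis[4-(tert-butyldimethylsilyloxy)phenyl]-3,6-dihydroxy-1,4-benzoquinone
Product: 13 2,5-bis[4-(tert-butyldimethylsilyloxy)phenyl]-3,6-dioxocyclohexa-1,4-diene-1,4-diyl bis[(2Z,4E)-hexa-2,4-dienoate], via dienoyl chloride 12 (not isolated)
Conditions: 11 (2.4 equiv), 1-chloro-N,N,2-trimethylprop-1-en-1-amine, CH2Cl2, 0 °C; then 7, 2,6-lutidine, −20 to 0 °C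
Reagents that add atoms: none
Why: The α-chloroenamine forms the acid chloride without HCl or a nucleophilic catalyst, which protects the 2Z geometry; the enolic hydroxyls of 7 are vinylogous carboxylic acids whose lutidinium salts should be O-acylated like carboxylates. The hindered, weak base is unlikely to trigger vinylketene formation.

Step 8
Reactants: 13 2,5-bis[4-(tert-butyldimethylsilyloxy)phenyl]-3,6-dioxocyclohexa-1,4-diene-1,4-diyl bis[(2Z,4E)-hexa-2,4-dienoate]
Product: 15 2,5-bis[4-(tert-butyldimethylsilyloxy)phenyl]-3,6-bis(tert-butyldimethylsilyloxy)-1,4-phenylene bis[(2Z,4E)-hexa-2,4-dienoate], via hydroquinone diester 14 (not isolated)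
Conditions: aqueous Na2S2O4, CH2Cl2, rt, degassed; organic phase dried (Na2SO4) under argon; then TBSOTf, 2,6-lutidine, 0 °C
Reagents that add atoms: tert-butyldimethylsilyl trifluoromethanesulfonate, CC(C)(C)[Si](C)(C)OS(=O)(=O)C(F)(F)F
Why: Quinone reduction by Na2S2O4 followed by silyl triflate silylation of the two new phenols, which are exactly the former carbonyl oxygens; the triflate is reactive enough for flanked phenols and lutidine is too weak a base to promote an ortho acyl shift. 14 is air-sensitive and is therefore not isolated.

Step 9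
Reactants: 15 2,5-bis[4-(tert-butyldimethylsilyloxy)phenyl]-3,6-bis(tert-butyldimethylsilyloxy)-1,4-phenylene bis[(2Z,4E)-hexa-2,4-dienoate]
Product: 16 2,5-bis[4-(tert-butyldimethylsilyloxy)phenyl]-3,6-bis(tert-butyldimethylsilyloxy)-1,4-phenylene bis{(2Z)-3-[(2S,3S)-3-methyloxiran-2-yl]prop-2-enoate}
Conditions: 1,2:4,5-di-O-isopropylidene-β-L-erythro-2,3-hexodiulo-2,6-pyranose (0.6 equiv), KHSO5 (as 2KHSO5·KHSO4·K2SO4) and K2CO3 added slowly and separately, Bu4NHSO4 (cat.), MeCN/CH2(OMe)2, aqueous Na2B4O7 buffer with Na2H2EDTA, pH about 10.5, 0 °C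
Reagents that add atoms: potassium peroxymonosulfate, [K+].[O-]S(=O)(=O)OO
Why: KHSO5 adds to the carbonyl of the chiral ketone and the adduct closes with loss of sulfate to a dioxirane, which transfers one oxygen atom to the alkene and returns the ketone; the high pH protects the catalyst from Baeyer–Villiger decay. The closest known reaction type is the Shi epoxidation of trans-disubstituted alkenes and of conjugated dienoates, which are oxidised at the alkene remote from the ester. Each oxirane is closed by a concerted oxygen-atom transfer through a spiro transition state, a [2+1] event in which both C–O bonds form on one face at once, so no exo or endo closure mode applies and the E geometry of C4=C5 becomes the trans oxirane. The relative configuration at C4 and C5 therefore comes from the alkene geometry and the absolute configuration (4S,5S on both arms) from the catalyst: the D-configured ketone gives the R,R oxide from trans-β-methylstyrene, the alkenyl group at C4 takes the CIP rank of phenyl, and so the L-configured ketone is needed. Site selectivity for C4=C5 over C2=C3 rests on the electrophilic dioxirane, since C2=C3 is deactivated by the ester and, being cis, fits this catalyst poorly. Chemoselectivity rests on the substrate design: ring A has no free hydroxyl or C–H, each aryl ester is shielded by an ortho aryl ring and an ortho silyloxy group, and 0 °C with slow addition limits attack of hydroxide or SO5 dianion on the esters. The two arms react independently, and an arm oxidised on the wrong face ends in the meso diastereomer, which should be separable, so the enantiomeric purity of 16 is expected to exceed that of a single oxygen transfer.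

Step 10
Reactants: 16 2,5-bis[4-(tert-butyldimethylsilyloxy)phenyl]-3,6-bis(tert-butyldimethylsilyloxy)-1,4-phenylene bis{(2Z)-3-[(2S,3S)-3-methyloxiran-2-yl]prop-2-enoate}
Product: 18 2,5-bis(4-hydroxyphenyl)-3,6-dioxocyclohexa-1,4-diene-1,4-diyl bis{(2Z)-3-[(2S,3S)-3-methyloxiran-2-yl]prop-2-enoate}, via free hydroquinone 17 (not isolated)
Conditions: Bu4NF (4.4 equiv), AcOH (5.5 equiv), THF, 0 °C to rt; wash with pH 7 buffer (KH2PO4/K2HPO4); then Ag2O, MgSO4, EtOAc, 0 °C
Reagents that add atoms: none
Why: Acetic acid-buffered fluoride desilylation should free all four aryl oxygens without phenoxide that could open an oxirane or transfer an acyl group, and Ag2O then dehydrogenates the hydroquinone to the quinone under neutral conditions. A single ortho acyl shift in 17 gives a meta diester, but a second one regenerates a para diester identical with 17 because ring A is centrosymmetric, so immediate oxidation should funnel the material to 18. No stereocentre or alkene is touched.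

## Compound list

1 | tetrabromo-1,4-benzoquinone (bromanil) | O=C1C(Br)=C(Br)C(=O)C(Br)=C1Br | starting material
2 | 2,5-dibromo-3,6-dimethoxy-1,4-benzoquinone | COC1=C(Br)C(=O)C(OC)=C(Br)C1=O | intermediate
3 | [4-(tert-butyldimethylsilyloxy)phenyl]boronic acid | CC(C)(C)[Si](C)(C)Oc1ccc(B(O)O)cc1 | starting material
4 | 2,5-bis[4-(tert-butyldimethylsilyloxy)phenyl]-3,6-dimethoxy-1,4-benzoquinone | COC1=C(c2ccc(O[Si](C)(C)C(C)(C)C)cc2)C(=O)C(OC)=C(c2ccc(O[Si](C)(C)C(C)(C)C)cc2)C1=O | intermediate
5 | 2,5-dihydroxy-3,6-bis(4-hydroxyphenyl)-1,4-benzoquinone (atromentin) | OC1=C(c2ccc(O)cc2)C(=O)C(O)=C(c2ccc(O)cc2)C1=O | intermediate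
6 | 2,5-bis(tert-butyldimethylsilyloxy)-3,6-bis[4-(tert-butyldimethylsilyloxy)phenyl]-1,4-benzoquinone | CC(C)(C)[Si](C)(C)OC1=C(c2ccc(O[Si](C)(C)C(C)(C)C)cc2)C(=O)C(O[Si](C)(C)C(C)(C)C)=C(c2ccc(O[Si](C)(C)C(C)(C)C)cc2)C1=O | intermediate
7 | 2,5-bis[4-(tert-butyldimethylsilyloxy)phenyl]-3,6-dihydroxy-1,4-benzoquinone | OC1=C(c2ccc(O[Si](C)(C)C(C)(C)C)cc2)C(=O)C(O)=C(c2ccc(O[Si](C)(C)C(C)(C)C)cc2)C1=O | intermediate
8 | (E)-but-2-enal (crotonaldehyde) | C/C=C/C=O | starting material
9 | methyl 2-[bis(2,2,2-trifluoroethoxy)phosphoryl]acetate | COC(=O)CP(=O)(OCC(F)(F)F)OCC(F)(F)F | starting material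
10 | methyl (2Z,4E)-hexa-2,4-dienoate | C/C=C/C=C\C(=O)OC | intermediate
11 | (2Z,4E)-hexa-2,4-dienoic acid | C/C=C/C=C\C(=O)O | intermediate
12 | (2Z,4E)-hexa-2,4-dienoyl chloride | C/C=C/C=C\C(=O)Cl | intermediate
13 | 2,5-bis[4-(tert-butyldimethylsilyloxy)phenyl]-3,6-dioxocyclohexa-1,4-diene-1,4-diyl bis[(2Z,4E)-hexa-2,4-dienoate] | C/C=C/C=C\C(=O)OC1=C(c2ccc(O[Si](C)(C)C(C)(C)C)cc2)C(=O)C(OC(=O)/C=C\C=C\C)=C(c2ccc(O[Si](C)(C)C(C)(C)C)cc2)C1=O | intermediate
14 | 2,5-bis[4-(tert-butyldimethylsilyloxy)phenyl]-3,6-dihydroxy-1,4-phenylene bis[(2Z,4E)-hexa-2,4-dienoate] | C/C=C/C=C\C(=O)Oc1c(-c2ccc(O[Si](C)(C)C(C)(C)C)cc2)c(O)c(OC(=O)/C=C\C=C\C)c(-c2ccc(O[Si](C)(C)C(C)(C)C)cc2)c1O | intermediate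
15 | 2,5-bis[4-(tert-butyldimethylsilyloxy)phenyl]-3,6-bis(tert-butyldimethylsilyloxy)-1,4-phenylene bis[(2Z,4E)-hexa-2,4-dienoate] | C/C=C/C=C\C(=O)Oc1c(-c2ccc(O[Si](C)(C)C(C)(C)C)cc2)c(O[Si](C)(C)C(C)(C)C)c(OC(=O)/C=C\C=C\C)c(-c2ccc(O[Si](C)(C)C(C)(C)C)cc2)c1O[Si](C)(C)C(C)(C)C | intermediate
16 | 2,5-bis[4-(tert-butyldimethylsilyloxy)phenyl]-3,6-bis(tert-butyldimethylsilyloxy)-1,4-phenylene bis{(2Z)-3-[(2S,3S)-3-methyloxiran-2-yl]prop-2-enoate} | C[C@@H]1O[C@H]1/C=C\C(=O)Oc1c(-c2ccc(O[Si](C)(C)C(C)(C)C)cc2)c(O[Si](C)(C)C(C)(C)C)c(OC(=O)/C=C\[C@@H]2O[C@H]2C)c(-c2ccc(O[Si](C)(C)C(C)(C)C)cc2)c1O[Si](C)(C)C(C)(C)C | intermediate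
17 | 3,6-dihydroxy-2,5-bis(4-hydroxyphenyl)-1,4-phenylene bis{(2Z)-3-[(2S,3S)-3-methyloxiran-2-yl]prop-2-enoate} | C[C@@H]1O[C@H]1/C=C\C(=O)Oc1c(-c2ccc(O)cc2)c(O)c(OC(=O)/C=C\[C@@H]2O[C@H]2C)c(-c2ccc(O)cc2)c1O | intermediate
18 | 2,5-bis(4-hydroxyphenyl)-3,6-dioxocyclohexa-1,4-diene-1,4-diyl bis{(2Z)-3-[(2S,3S)-3-methyloxiran-2-yl]prop-2-enoate} | C[C@@H]1O[C@H]1/C=C\C(=O)OC1=C(c2ccc(O)cc2)C(=O)C(OC(=O)/C=C\[C@@H]2O[C@H]2C)=C(c2ccc(O)cc2)C1=O | target

## Step count and least certain steps

Total: 10 steps. Longest linear sequence: 8 steps (steps 1, 2, 3, 4, 7, 8, 9, 10); the arm (steps 5 and 6) joins at step 7.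

**Step 9 (key step).** The most likely failures are slow oxygen transfer to a dienoate made more electron-poor by its aryl ester, so that the ketone is spent before both arms have reacted, and cleavage of the aryl esters by hydroxide or SO5 dianion during a long reaction. Insufficient face selectivity would divert material into the meso diastereomer. The fallback moves the oxygen transfer to the small ester, a proven substrate class; it sets out from 10, uses 7, and rejoins the route at 18. Compound 10 is epoxidised with the same ketone to methyl (2Z)-3-[(2S,3S)-3-methyloxiran-2-yl]prop-2-enoate F1. LiOH gives lithium (2Z)-3-[(2S,3S)-3-methyloxiran-2-yl]prop-2-enoate F2, which is never acidified. Pivaloyl chloride at −30 °C converts it into the mixed anhydride (2Z)-3-[(2S,3S)-3-methyloxiran-2-yl]prop-2-enoic pivalic anhydride F3. This acylates the lutidinium salt of 7 to the bis(TBS) ether of the target F4, from which buffered fluoride (Bu4NF/AcOH) frees the two phenols to give 18.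

**Step 7.** The 2Z geometry may be eroded during carboxyl activation by reversible addition of chloride or amine to the dienoyl chloride, and the vinylogous anhydride may transfer its acyl group back during work-up. The fallback acylates phenols at the hydroquinone level instead; it sets out from 5 and rejoins at 15, bypassing steps 7 and 8. Compound 6 is isolated this time by non-aqueous work-up and hydrogenated (H2, Pd/C, EtOAc) to 2,5-bis[4-(tert-butyldimethylsilyloxy)phenyl]-3,6-bis(tert-butyldimethylsilyloxy)benzene-1,4-diol F5. Its two hydroxyls are esterified with 11 (N,N'-diisopropylcarbodiimide, catalytic 4-(dimethylamino)pyridine, CH2Cl2, 0 °C) to give 15.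

**Step 10.** The two silyl ethers on ring A are flanked on both sides and may cleave slowly. Long exposure to fluoride and acetate could then cause acyl transfer, ester cleavage or opening of the vinyl oxiranes, and a slow oxidation would give the ortho acyl shift time to compete. The fallback uses more labile silicon on ring A; it sets out from 14 and rejoins at 17. Compound 14 is silylated with TESOTf and 2,6-lutidine to 2,5-bis[4-(tert-butyldimethylsilyloxy)phenyl]-3,6-bis(triethylsilyloxy)-1,4-phenylene bis[(2Z,4E)-hexa-2,4-dienoate] F6. Epoxidation as in step 9 gives 2,5-bis[4-(tert-butyldimethylsilyloxy)phenyl]-3,6-bis(triethylsilyloxy)-1,4-phenylene bis{(2Z)-3-[(2S,3S)-3-methyloxiran-2-yl]prop-2-enoate} F7. A much shorter buffered fluoride treatment should then give 17, which is oxidised with Ag2O as before.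

**Step 2.** The quinone may be reduced by the zerovalent palladium and phosphine system, the boronic acid may protodeboronate, or the coupling may stall after one aryl transfer. The fallback couples at the arene level; it sets out from 2 and rejoins at 5.
- Compound 2 is reduced (Na2S2O4) and methylated (Me2SO4, K2CO3, acetone) to 1,4-dibromo-2,3,5,6-tetramethoxybenzene F8.
- Twofold Suzuki–Miyaura coupling with 3 (2.4 equiv; Pd(OAc)2, 2-dicyclohexylphosphino-2',6'-dimethoxybiphenyl, K3PO4, toluene/H2O, 100 °C) gives 4,4''-bis(tert-butyldimethylsilyloxy)-2',3',5',6'-tetramethoxy-1,1':4',1''-terphenyl F9.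
- BBr3 (CH2Cl2, −78 °C to rt, aqueous work-up) removes all methyl and silyl groups to give 1,1':4',1''-terphenyl-2',3',4,4'',5',6'-hexol F10.
- F10 is oxidised by air to 5.

## Further compounds

F1 | step 9 | methyl (2Z)-3-[(2S,3S)-3-methyloxiran-2-yl]prop-2-enoate | C[C@@H]1O[C@H]1/C=C\C(=O)OC
F2 | step 9 | lithium (2Z)-3-[(2S,3S)-3-methyloxiran-2-yl]prop-2-enoate | C[C@@H]1O[C@H]1/C=C\C(=O)[O-].[Li+]
F3 | step 9 | (2Z)-3-[(2S,3S)-3-methyloxiran-2-yl]prop-2-enoic pivalic anhydride | C[C@@H]1O[C@H]1/C=C\C(=O)OC(=O)C(C)(C)C
F4 | step 9 | 2,5-bis[4-(tert-butyldimethylsilyloxy)phenyl]-3,6-dioxocyclohexa-1,4-diene-1,4-diyl bis{(2Z)-3-[(2S,3S)-3-methyloxiran-2-yl]prop-2-enoate} | C[C@@H]1O[C@H]1/C=C\C(=O)OC1=C(c2ccc(O[Si](C)(C)C(C)(C)C)cc2)C(=O)C(OC(=O)/C=C\[C@@H]2O[C@H]2C)=C(c2ccc(O[Si](C)(C)C(C)(C)C)cc2)C1=O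
F5 | step 7 | 2,5-bis[4-(tert-butyldimethylsilyloxy)phenyl]-3,6-bis(tert-butyldimethylsilyloxy)benzene-1,4-diol | Oc1c(-c2ccc(O[Si](C)(C)C(C)(C)C)cc2)c(O[Si](C)(C)C(C)(C)C)c(O)c(-c2ccc(O[Si](C)(C)C(C)(C)C)cc2)c1O[Si](C)(C)C(C)(C)C
F6 | step 10 | 2,5-bis[4-(tert-butyldimethylsilyloxy)phenyl]-3,6-bis(triethylsilyloxy)-1,4-phenylene bis[(2Z,4E)-hexa-2,4-dienoate] | C/C=C/C=C\C(=O)Oc1c(-c2ccc(O[Si](C)(C)C(C)(C)C)cc2)c(O[Si](CC)(CC)CC)c(OC(=O)/C=C\C=C\C)c(-c2ccc(O[Si](C)(C)C(C)(C)C)cc2)c1O[Si](CC)(CC)CC
F7 | step 10 | 2,5-bis[4-(tert-butyldimethylsilyloxy)phenyl]-3,6-bis(triethylsilyloxy)-1,4-phenylene bis{(2Z)-3-[(2S,3S)-3-methyloxiran-2-yl]prop-2-enoate} | C[C@@H]1O[C@H]1/C=C\C(=O)Oc1c(-c2ccc(O[Si](C)(C)C(C)(C)C)cc2)c(O[Si](CC)(CC)CC)c(OC(=O)/C=C\[C@@H]2O[C@H]2C)c(-c2ccc(O[Si](C)(C)C(C)(C)C)cc2)c1O[Si](CC)(CC)CC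
F8 | step 2 | 1,4-dibromo-2,3,5,6-tetramethoxybenzene | COc1c(OC)c(Br)c(OC)c(OC)c1Br
F9 | step 2 | 4,4''-bis(tert-butyldimethylsilyloxy)-2',3',5',6'-tetramethoxy-1,1':4',1''-terphenyl | COc1c(OC)c(-c2ccc(O[Si](C)(C)C(C)(C)C)cc2)c(OC)c(OC)c1-c1ccc(O[Si](C)(C)C(C)(C)C)cc1
F10 | step 2 | 1,1':4',1''-terphenyl-2',3',4,4'',5',6'-hexol | Oc1ccc(cc1)-c1c(O)c(O)c(-c2ccc(O)cc2)c(O)c1O
A1 | alternative 1 | 3-(4-hydroxyphenyl)-2-oxopropanoic acid | OC(=O)C(=O)Cc1ccc(O)cc1
A2 | alternative 1 | S-ethyl 3-[4-(tert-butyldimethylsilyloxy)phenyl]-2-oxopropanethioate | CCSC(=O)C(=O)Cc1ccc(O[Si](C)(C)C(C)(C)C)cc1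
A3 | alternative 1 | 2,5-bis[4-(tert-butyldimethylsilyloxy)phenyl]-3,6-dihydroxy-1,4-benzoquinone | OC1=C(c2ccc(O[Si](C)(C)C(C)(C)C)cc2)C(=O)C(O)=C(c2ccc(O[Si](C)(C)C(C)(C)C)cc2)C1=O
A4 | alternative 2 | 4-hydroxy-3-methoxy-4-{2-methoxy-1-[4-(tert-butyldimethylsilyloxy)phenyl]ethenyl}-2-[4-(tert-butyldimethylsilyloxy)phenyl]cyclobut-2-en-1-one (racemic, alkene geometry left open) | COC=C(c1ccc(O[Si](C)(C)C(C)(C)C)cc1)C1(O)C(OC)=C(c2ccc(O[Si](C)(C)C(C)(C)C)cc2)C1=O
A5 | alternative 2 | 2,5-bis[4-(tert-butyldimethylsilyloxy)phenyl]-3,6-dimethoxybenzene-1,4-diol | Oc1c(-c2ccc(O[Si](C)(C)C(C)(C)C)cc2)c(OC)c(O)c(-c2ccc(O[Si](C)(C)C(C)(C)C)cc2)c1OC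
A6 | alternative 3 | 2,5-dihydroxy-1,4-benzoquinone | OC1=CC(=O)C(O)=CC1=O
A7 | alternative 3 | 3,6-dioxocyclohexa-1,4-diene-1,4-diyl bis{(2Z)-3-[(2S,3S)-3-methyloxiran-2-yl]prop-2-enoate} | C[C@@H]1O[C@H]1/C=C\C(=O)OC1=CC(=O)C(OC(=O)/C=C\[C@@H]2O[C@H]2C)=CC1=O
A8 | alternative 3 | 2,5-bis[4-(tert-butyldimethylsilyloxy)phenyl]-3,6-dioxocyclohexa-1,4-diene-1,4-diyl bis{(2Z)-3-[(2S,3S)-3-methyloxiran-2-yl]prop-2-enoate} | C[C@@H]1O[C@H]1/C=C\C(=O)OC1=C(c2ccc(O[Si](C)(C)C(C)(C)C)cc2)C(=O)C(OC(=O)/C=C\[C@@H]2O[C@H]2C)=C(c2ccc(O[Si](C)(C)C(C)(C)C)cc2)C1=O
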